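**Retrosynthetic overview**

1. The target is reached from the all-trans tetralin 2,3-diester 14 by ester reduction and O-debenzylation; both hydroxymethyl groups are carried as esters.
2. Ring B is opened at the C2–C3 bond: 14 comes from open-chain diester 12 by intramolecular oxidative coupling of its bis-enolate. This is the only ring formed in the route; ring A and the guaiacyl ring C are bought as arenes.
3. Enabling feature: C2 and C3 each carry the carbon that ends as CH2OH. At the ester level they are two enolisable α-carbons on ortho-related three-carbon arms of ring A, six atoms apart, with the C1 stereocentre next to C2.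
4. C1 is set by a rhodium-catalysed asymmetric 1,4-arylation of cinnamate 10, which also attaches ring C; C2 and C3 are then relayed from C1 in the ring closure.
5. Cinnamate 10 comes from hydrocinnamic acid 7 by carboxylate-directed C–H olefination; 7 comes from 2,3,4-trihydroxybenzaldehyde.

Key step: step 7

Remark on numbering: tetralin numbering is used. C1 carries ring C, C2 and C3 carry the hydroxymethyl groups, C4 is the benzylic CH2, and ring A carries 5,6-OMe and 7-OH. The target is (1R,2S,3S), all-trans.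
Assumption: both enantiomers of the chiral diene ligand in step 6 are available, and the one that delivers the aryl group to the Si face of the β-carbon is used.

**Step 1**
Reactants: 1 2,3,4-trihydroxybenzaldehyde
Product: 2 4-(benzyloxy)-2,3-dihydroxybenzaldehyde
Conditions: BnBr (1.0 equiv), NaHCO3 (1.5 equiv), KI (cat.), MeCN, 80 °C
Reagents that add atoms: benzyl bromide, BrCc1ccccc1
Why: Williamson etherification; the 4-OH, para to the formyl group and not hydrogen-bonded to it, is the most acidic and should be the only phenol alkylated with a weak base.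

**Step 2**
Reactants: 2 4-(benzyloxy)-2,3-dihydroxybenzaldehyde
Product: 3 4-(benzyloxy)-2,3-dimethoxybenzaldehyde
Conditions: MeI (3 equiv), K2CO3 (3 equiv), DMF, 40 °C
Reagents that add atoms: iodomethane, CI
Why: Exhaustive Williamson O-methylation of the two remaining phenols, the chelated 2-OH included under these forcing conditions.

**Step 3**
Reactants: 3 4-(benzyloxy)-2,3-dimethoxybenzaldehyde; 4 Meldrum's acid
Product: 7 3-[4-(benzyloxy)-2,3-dimethoxyphenyl]propanoic acid, via arylidene Meldrum's acid 5 (not isolated), via benzyl Meldrum's acid 6 (not isolated)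
Conditions: HCO2H/Et3N (5:2), 95–100 °C; aq. HCl work-up
Reagents that add atoms: none
Why: One-pot reductive Knoevenagel condensation: the arylidene Meldrum's acid is reduced by formate hydride transfer and the alkylated Meldrum's acid loses acetone and CO2 on heating; no metal is present, so the benzyl ether is untouched.

**Step 4**
Reactants: 7 3-[4-(benzyloxy)-2,3-dimethoxyphenyl]propanoic acid; 8 tert-butyl acrylate
Product: 9 3-{4-(benzyloxy)-6-[(1E)-3-tert-butoxy-3-oxoprop-1-en-1-yl]-2,3-dimethoxyphenyl}propanoic acid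
Conditions: Pd(OAc)2 (5 mol %), Ac-Ile-OH (10 mol %), KHCO3 (2 equiv), O2 (1 atm), t-AmylOH, 90 °C; acidic work-up
Reagents that add atoms: none
Why: Carboxylate-directed ortho C–H palladation by divalent palladium, acrylate insertion and β-hydride elimination (oxidative Heck, Fujiwara–Moritani type, known for 3-arylpropanoic acids) should give the E-cinnamate; C6 is the only ortho C–H because C2 carries OMe, and O2 reoxidises zerovalent palladium.

**Step 5**
Reactants: 9 3-{4-(benzyloxy)-6-[(1E)-3-tert-butoxy-3-oxoprop-1-en-1-yl]-2,3-dimethoxyphenyl}propanoic acid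
Product: 10 methyl 3-{4-(benzyloxy)-6-[(1E)-3-tert-butoxy-3-oxoprop-1-en-1-yl]-2,3-dimethoxyphenyl}propanoate
Conditions: MeI (1.5 equiv), K2CO3 (1.5 equiv), DMF, rt
Reagents that add atoms: iodomethane, CI
Why: Carboxylate O-alkylation; no other acidic site is present and the tert-butyl enoate is inert.

**Step 6**
Reactants: 10 methyl 3-{4-(benzyloxy)-6-[(1E)-3-tert-butoxy-3-oxoprop-1-en-1-yl]-2,3-dimethoxyphenyl}propanoate; 11 [4-(benzyloxy)-3-methoxyphenyl]boronic acid
Product: 12 tert-butyl (3R)-3-[4-(benzyloxy)-3-methoxyphenyl]-3-[5-(benzyloxy)-3,4-dimethoxy-2-(3-methoxy-3-oxopropyl)phenyl]propanoate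
Conditions: [RhCl(C2H4)2]2 (2.5 mol %), enantiopure 2,5-diphenylbicyclo[2.2.2]octa-2,5-diene (6 mol %), 11 (2 equiv), KOH (0.2 equiv), dioxane/H2O (10:1), 50 °C
Reagents that add atoms: none
Why: Hayashi–Miyaura asymmetric 1,4-addition: the aryl complex of monovalent rhodium inserts the enoate inside the chiral diene pocket and water protonates the oxa-π-allyl intermediate; aryl delivery to the Si face of the β-carbon sets C1 as R.

**Step 7**
Reactants: 12 tert-butyl (3R)-3-[4-(benzyloxy)-3-methoxyphenyl]-3-[5-(benzyloxy)-3,4-dimethoxy-2-(3-methoxy-3-oxopropyl)phenyl]propanoate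
Product: 14 2-tert-butyl 3-methyl (1R,2S,3S)-7-(benzyloxy)-1-[4-(benzyloxy)-3-methoxyphenyl]-5,6-dimethoxy-1,2,3,4-tetrahydronaphthalene-2,3-dicarboxylate, via dilithium bis-enolate 13 (not isolated)
Conditions: commercial LDA (2.2 equiv), THF, −78 °C, slow addition of 12 (0.02 M); then anhydrous CuCl2 (2.2 equiv) in DMF/THF, −78 → 0 °C
Reagents that add atoms: none
Why: Double deprotonation gives bis(ester enolate) 13; one-electron oxidation of one enolate by divalent copper gives an α-ester radical (or copper-bound enolate) that is trapped by the second enolate carbon, and a second electron transfer to CuCl2 delivers the succinate, which is the intramolecular oxidative enolate–enolate coupling of a diester dianion, a reaction type established for closing three- to six-membered rings. Ring B closes in a 6-exo-trig mode (the C3 radical adds to C2 of the enolate C=C, whose other carbon stays outside the ring), and the ortho arrangement of the two arms on ring A holds the termini six atoms apart and pre-organised. C2 is controlled by the C1 stereocentre: with C1–H eclipsing the enolate plane (allylic 1,3-strain), the tethered C3 terminus must approach from the face that carries ring A, so the new bond forms anti to the guaiacyl group and the ester ends trans to it (2S). C3 is set in the same half-chair transition state, where both alkoxycarbonyl units sit pseudo-equatorial, giving the 2,3-trans relationship (3S). The step needs ring closure to beat intermolecular coupling, which the short rigid tether and high dilution should secure, and trans,trans diastereoselection, which is also the thermodynamic arrangement (all three substituents equatorial), so a cis isomer could be converged on 14 with catalytic t-BuOK in t-BuOH because both new centres are α to esters. Exactly two equivalents of base and oxidant are used to avoid further oxidation of the product succinate to a dihydronaphthalene.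

**Step 8**
Reactants: 14 2-tert-butyl 3-methyl (1R,2S,3S)-7-(benzyloxy)-1-[4-(benzyloxy)-3-methoxyphenyl]-5,6-dimethoxy-1,2,3,4-tetrahydronaphthalene-2,3-dicarboxylate
Product: 15 [(1R,2S,3S)-7-(benzyloxy)-1-[4-(benzyloxy)-3-methoxyphenyl]-5,6-dimethoxy-1,2,3,4-tetrahydronaphthalene-2,3-diyl]dimethanol
Conditions: LiAlH4 (4 equiv), THF, 0 °C → reflux; aqueous NaOH work-up
Reagents that add atoms: none
Why: Hydride reduction of both esters to primary alcohols; the benzyl ethers are inert and the α-centres already hold the thermodynamic all-trans arrangement, so no stereocentre should change.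

**Step 9**
Reactants: 15 [(1R,2S,3S)-7-(benzyloxy)-1-[4-(benzyloxy)-3-methoxyphenyl]-5,6-dimethoxy-1,2,3,4-tetrahydronaphthalene-2,3-diyl]dimethanol
Product: 16 (1R,2S,3S)-1-(4-hydroxy-3-methoxyphenyl)-2,3-bis(hydroxymethyl)-5,6-dimethoxy-1,2,3,4-tetrahydronaphthalen-7-ol
Conditions: H2 (1 atm), Pd/C (10 %), EtOAc/MeOH, rt
Reagents that add atoms: none
Why: Hydrogenolysis of the two aryl benzyl ethers over palladium on carbon; nothing else is reducible under these conditions and the stereocentres are not involved.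

**Compound list**

1 | 2,3,4-trihydroxybenzaldehyde | O=Cc1ccc(O)c(O)c1O | starting material
2 | 4-(benzyloxy)-2,3-dihydroxybenzaldehyde | O=Cc1ccc(OCc2ccccc2)c(O)c1O | intermediate
3 | 4-(benzyloxy)-2,3-dimethoxybenzaldehyde | COc1c(C=O)ccc(OCc2ccccc2)c1OC | intermediate
4 | Meldrum's acid (2,2-dimethyl-1,3-dioxane-4,6-dione) | CC1(C)OC(=O)CC(=O)O1 | starting material
5 | 5-[4-(benzyloxy)-2,3-dimethoxybenzylidene]-2,2-dimethyl-1,3-dioxane-4,6-dione (not isolated) | COc1c(C=C2C(=O)OC(C)(C)OC2=O)ccc(OCc2ccccc2)c1OC | intermediate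
6 | 5-[4-(benzyloxy)-2,3-dimethoxybenzyl]-2,2-dimethyl-1,3-dioxane-4,6-dione (not isolated) | COc1c(CC2C(=O)OC(C)(C)OC2=O)ccc(OCc2ccccc2)c1OC | intermediate
7 | 3-[4-(benzyloxy)-2,3-dimethoxyphenyl]propanoic acid | COc1c(CCC(=O)O)ccc(OCc2ccccc2)c1OC | intermediate
8 | tert-butyl acrylate | C=CC(=O)OC(C)(C)C | starting material
9 | 3-{4-(benzyloxy)-6-[(1E)-3-tert-butoxy-3-oxoprop-1-en-1-yl]-2,3-dimethoxyphenyl}propanoic acid | COc1c(CCC(=O)O)c(/C=C/C(=O)OC(C)(C)C)cc(OCc2ccccc2)c1OC | intermediate
10 | methyl 3-{4-(benzyloxy)-6-[(1E)-3-tert-butoxy-3-oxoprop-1-en-1-yl]-2,3-dimethoxyphenyl}propanoate | COC(=O)CCc1c(/C=C/C(=O)OC(C)(C)C)cc(OCc2ccccc2)c(OC)c1OC | intermediate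
11 | [4-(benzyloxy)-3-methoxyphenyl]boronic acid | COc1cc(B(O)O)ccc1OCc1ccccc1 | starting material
12 | tert-butyl (3R)-3-[4-(benzyloxy)-3-methoxyphenyl]-3-[5-(benzyloxy)-3,4-dimethoxy-2-(3-methoxy-3-oxopropyl)phenyl]propanoate | COc1cc([C@@H](CC(=O)OC(C)(C)C)c2cc(OCc3ccccc3)c(OC)c(OC)c2CCC(=O)OC)ccc1OCc1ccccc1 | intermediate
13 | dilithium bis-enolate of 12 (not isolated) | COc1cc([C@@H](C=C(O[Li])OC(C)(C)C)c2cc(OCc3ccccc3)c(OC)c(OC)c2CC=C(O[Li])OC)ccc1OCc1ccccc1 | intermediate
14 | 2-tert-butyl 3-methyl (1R,2S,3S)-7-(benzyloxy)-1-[4-(benzyloxy)-3-methoxyphenyl]-5,6-dimethoxy-1,2,3,4-tetrahydronaphthalene-2,3-dicarboxylate | COc1cc([C@@H]2c3cc(OCc4ccccc4)c(OC)c(OC)c3C[C@H](C(=O)OC)[C@H]2C(=O)OC(C)(C)C)ccc1OCc1ccccc1 | intermediate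
15 | [(1R,2S,3S)-7-(benzyloxy)-1-[4-(benzyloxy)-3-methoxyphenyl]-5,6-dimethoxy-1,2,3,4-tetrahydronaphthalene-2,3-diyl]dimethanol | COc1cc([C@@H]2c3cc(OCc4ccccc4)c(OC)c(OC)c3C[C@H](CO)[C@H]2CO)ccc1OCc1ccccc1 | intermediate
16 | (1R,2S,3S)-1-(4-hydroxy-3-methoxyphenyl)-2,3-bis(hydroxymethyl)-5,6-dimethoxy-1,2,3,4-tetrahydronaphthalen-7-ol, equivalently (6S,7S,8R)-8-(4-hydroxy-3-methoxyphenyl)-6,7-bis(hydroxymethyl)-3,4-dimethoxy-5,6,7,8-tetrahydronaphthalen-2-ol | COc1cc([C@@H]2c3cc(O)c(OC)c(OC)c3C[C@H](CO)[C@H]2CO)ccc1O | target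

**Step count and risks**

Total step count: 9. Longest linear sequence: 9 steps, from 2,3,4-trihydroxybenzaldehyde.

The three steps most likely to fail:

Step 7. Intermolecular coupling or α-chlorination of the enolates may outrun ring closure, or the configuration at C1 may be relayed incompletely to C2 and C3. The fallback sets out from 12 and puts the coupling under auxiliary control. Saponification of the methyl ester (LiOH, THF/H2O) and acidolysis of the tert-butyl ester (TFA, CH2Cl2) would give (3R)-3-[4-(benzyloxy)-3-methoxyphenyl]-3-[5-(benzyloxy)-2-(2-carboxyethyl)-3,4-dimethoxyphenyl]propanoic acid F1. Double N-acylation of (R)-4-benzyl-1,3-oxazolidin-2-one (DCC, DMAP, CH2Cl2) would give the bis(N-acyloxazolidinone) F2. Its dilithium bis-enolate F3 (LDA, THF, −78 °C) would be oxidised with CuCl2 in the known intramolecular oxidative coupling of bis-imide enolates, where the facial bias of both (R)-auxiliaries corresponds to 2S,3S, to give the cyclised bis-imide F4. LiBH4 (THF, H2O) would reduce off both auxiliaries and the route is rejoined at 15.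

Step 4. Palladation of the electron-rich ring may be slow or unselective, or the substrate may degrade oxidatively under O2 at 90 °C. The fallback sets out from 7 and uses classical chemistry with forced regiochemistry. Oxalyl chloride (cat. DMF) would give 3-[4-(benzyloxy)-2,3-dimethoxyphenyl]propanoyl chloride F5. Intramolecular Friedel–Crafts acylation (SnCl4, CH2Cl2, −20 °C), which can only close onto C6, would give 6-(benzyloxy)-4,5-dimethoxyindan-1-one F6. Baeyer–Villiger oxidation (mCPBA, NaHCO3, CH2Cl2) with migration of the electron-rich aryl group would give 7-(benzyloxy)-5,6-dimethoxychroman-2-one F7. Methanolysis (NaOMe, MeOH, 0 °C) would give methyl 3-[4-(benzyloxy)-6-hydroxy-2,3-dimethoxyphenyl]propanoate F8, which is triflated at once (PhNTf2, Et3N) to methyl 3-[4-(benzyloxy)-2,3-dimethoxy-6-(trifluoromethanesulfonyloxy)phenyl]propanoate F9. A Heck reaction of F9 with 8 (Pd(OAc)2, dppp, Et3N, DMF, 90 °C) would rejoin the route at 10, so step 5 is not needed.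

Step 6. The ortho-substituted, electron-rich cinnamate may insert slowly so that protodeboronation competes, or facial selectivity may be insufficient. The fallback sets out from 10 and replaces catalyst control by a covalent auxiliary. TFA (CH2Cl2) would give (2E)-3-[5-(benzyloxy)-3,4-dimethoxy-2-(3-methoxy-3-oxopropyl)phenyl]prop-2-enoic acid F10. Coupling with (S)-4-phenyl-1,3-oxazolidin-2-one (DCC, DMAP) would give the N-enoyl imide F11. [4-(Benzyloxy)-3-methoxyphenyl]magnesium bromide F12, made from commercial 1-(benzyloxy)-4-bromo-2-methoxybenzene and Mg, would add with CuBr·SMe2 (THF, −40 °C) anti to the phenyl group of the magnesium-chelated s-cis imide; this is expected to give the (3R)-adduct F13. LiOH/H2O2 (THF/H2O, 0 °C) would give (3R)-3-[4-(benzyloxy)-3-methoxyphenyl]-3-[5-(benzyloxy)-3,4-dimethoxy-2-(3-methoxy-3-oxopropyl)phenyl]propanoic acid F14. tert-Butylation (Boc2O, DMAP, t-BuOH) would rejoin the route at 12.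

**Further compounds**

F1 | step 7 | (3R)-3-[4-(benzyloxy)-3-methoxyphenyl]-3-[5-(benzyloxy)-2-(2-carboxyethyl)-3,4-dimethoxyphenyl]propanoic acid | COc1cc([C@@H](CC(=O)O)c2cc(OCc3ccccc3)c(OC)c(OC)c2CCC(=O)O)ccc1OCc1ccccc1
F2 | step 7 | bis-imide of F1 with two (4R)-4-benzyl-2-oxo-1,3-oxazolidin-3-yl groups | COc1cc([C@@H](CC(=O)N2[C@H](Cc3ccccc3)COC2=O)c2cc(OCc3ccccc3)c(OC)c(OC)c2CCC(=O)N2[C@H](Cc3ccccc3)COC2=O)ccc1OCc1ccccc1
F3 | step 7 | dilithium bis-enolate of F2 | COc1cc([C@@H](C=C(O[Li])N2[C@H](Cc3ccccc3)COC2=O)c2cc(OCc3ccccc3)c(OC)c(OC)c2CC=C(O[Li])N2[C@H](Cc3ccccc3)COC2=O)ccc1OCc1ccccc1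
F4 | step 7 | (1R,2S,3S)-7-(benzyloxy)-1-[4-(benzyloxy)-3-methoxyphenyl]-5,6-dimethoxy-2,3-bis{[(4R)-4-benzyl-2-oxo-1,3-oxazolidin-3-yl]carbonyl}-1,2,3,4-tetrahydronaphthalene | COc1cc([C@@H]2c3cc(OCc4ccccc4)c(OC)c(OC)c3C[C@H](C(=O)N3[C@H](Cc4ccccc4)COC3=O)[C@H]2C(=O)N2[C@H](Cc3ccccc3)COC2=O)ccc1OCc1ccccc1
F5 | step 4 | 3-[4-(benzyloxy)-2,3-dimethoxyphenyl]propanoyl chloride | COc1c(CCC(=O)Cl)ccc(OCc2ccccc2)c1OC
F6 | step 4 | 6-(benzyloxy)-4,5-dimethoxy-2,3-dihydro-1H-inden-1-one | COc1c(OC)c2c(cc1OCc1ccccc1)C(=O)CC2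
F7 | step 4 | 7-(benzyloxy)-5,6-dimethoxy-3,4-dihydro-2H-chromen-2-one | COc1c(OC)c2c(cc1OCc1ccccc1)OC(=O)CC2
F8 | step 4 | methyl 3-[4-(benzyloxy)-6-hydroxy-2,3-dimethoxyphenyl]propanoate | COC(=O)CCc1c(O)cc(OCc2ccccc2)c(OC)c1OC
F9 | step 4 | methyl 3-[4-(benzyloxy)-2,3-dimethoxy-6-(trifluoromethanesulfonyloxy)phenyl]propanoate | COC(=O)CCc1c(OS(=O)(=O)C(F)(F)F)cc(OCc2ccccc2)c(OC)c1OC
F10 | step 6 | (2E)-3-[5-(benzyloxy)-3,4-dimethoxy-2-(3-methoxy-3-oxopropyl)phenyl]prop-2-enoic acid | COC(=O)CCc1c(/C=C/C(=O)O)cc(OCc2ccccc2)c(OC)c1OC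
F11 | step 6 | methyl 3-[4-(benzyloxy)-2,3-dimethoxy-6-{(1E)-3-oxo-3-[(4S)-2-oxo-4-phenyl-1,3-oxazolidin-3-yl]prop-1-en-1-yl}phenyl]propanoate | COC(=O)CCc1c(/C=C/C(=O)N2[C@@H](c3ccccc3)COC2=O)cc(OCc2ccccc2)c(OC)c1OC
F12 | step 6 | [4-(benzyloxy)-3-methoxyphenyl]magnesium bromide | COc1cc([Mg]Br)ccc1OCc1ccccc1
F13 | step 6 | methyl 3-[4-(benzyloxy)-6-{(1R)-1-[4-(benzyloxy)-3-methoxyphenyl]-3-oxo-3-[(4S)-2-oxo-4-phenyl-1,3-oxazolidin-3-yl]propyl}-2,3-dimethoxyphenyl]propanoate | COc1cc([C@@H](CC(=O)N2[C@@H](c3ccccc3)COC2=O)c2cc(OCc3ccccc3)c(OC)c(OC)c2CCC(=O)OC)ccc1OCc1ccccc1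
F14 | step 6 | (3R)-3-[4-(benzyloxy)-3-methoxyphenyl]-3-[5-(benzyloxy)-3,4-dimethoxy-2-(3-methoxy-3-oxopropyl)phenyl]propanoic acid | COc1cc([C@@H](CC(=O)O)c2cc(OCc3ccccc3)c(OC)c(OC)c2CCC(=O)OC)ccc1OCc1ccccc1
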